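**Retrosynthetic overview**

- Target numbering: carbocycle C1(OMe)–C2H=C3(C7H2OBz)–C4(OH)–C5(OBz)–C6(OH). The strategy rests on C4 being a secondary allylic carbinol bonded directly to the alkene carbon C3, while C5, C6 and C1 carry the trans/cis oxygen pattern of C2, C3 and C4 of D-arabinose.
- Endgame: the two benzoates (O7, then O5) go onto a tetraol that is freed from a trans-fused 5,6-acetonide and an O7 silyl ether.
- Key disconnection C3–C4: intramolecular Nozaki–Hiyama–Kishi addition of a (Z)-alkenyl iodide (C3) to the sugar aldehyde (C4). This forms the only ring and the only new stereocentre.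
- Open-chain precursor from D-arabinose: C1 masked as the diethyl dithioacetal, O2/O3 as acetonide, O4 methylated, C5 oxidised and olefinated with an iodophosphonate that brings in ring C3 (C–I) and C7.

Key step: step 12

Remark: open-chain compounds carry carbohydrate locants and ring compounds the target locants; sugar C1, C2, C3, C4, C5 become ring C4, C5, C6, C1, C2, and ring C3 and C7 come from the phosphonate.

**Route**

Step 1
Reactants: 1 D-arabinose; 2 ethanethiol
Product: 3 D-arabinose diethyl dithioacetal
Conditions: EtSH (2.2 equiv), conc. HCl, 0 °C; crystallisation from ice-water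
Reagents that add atoms: ethanethiol (second equivalent), CCS
Why: acid-catalysed dithioacetalisation of the open-chain aldose takes up two molecules of thiol at C1, masks the aldehyde and leaves an acyclic tetraol; no stereocentre is touched.

Step 2
Reactants: 3 D-arabinose diethyl dithioacetal
Product: 4 2,3:4,5-di-O-isopropylidene-D-arabinose diethyl dithioacetal
Conditions: 2,2-dimethoxypropane (excess), acetone, p-TsOH·H2O (cat.), rt; Et3N quench
Reagents that add atoms: 2,2-dimethoxypropane, COC(C)(C)OC; 2,2-dimethoxypropane (second equivalent), COC(C)(C)OC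
Why: thermodynamic transacetalisation, one molecule of the ketal per diol; the threo 2,3-diol closes to the trans-disubstituted dioxolane and the terminal 4,5-diol takes the second acetonide.

Step 3
Reactants: 4 2,3:4,5-di-O-isopropylidene-D-arabinose diethyl dithioacetal
Product: 5 2,3-O-isopropylidene-D-arabinose diethyl dithioacetal
Conditions: AcOH/H2O (7:3), 40 °C, stopped before the internal acetal is attacked; recovered 4 recycled
Reagents that add atoms: none
Why: selective acetal hydrolysis; the monosubstituted terminal dioxolane should hydrolyse faster than the internal trans-disubstituted one.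

Step 4
Reactants: 5 2,3-O-isopropylidene-D-arabinose diethyl dithioacetal
Product: 6 5-O-(tert-butyldiphenylsilyl)-2,3-O-isopropylidene-D-arabinose diethyl dithioacetal
Conditions: TBDPSCl (1.05 equiv), imidazole, CH2Cl2, 0 °C → rt
Reagents that add atoms: tert-butyl(chloro)diphenylsilane, CC(C)(C)[Si](Cl)(c1ccccc1)c1ccccc1
Why: sterically controlled silylation of the primary hydroxyl leaves only sugar O4–H free.

Step 5
Reactants: 6 5-O-(tert-butyldiphenylsilyl)-2,3-O-isopropylidene-D-arabinose diethyl dithioacetal
Product: 7 5-O-(tert-butyldiphenylsilyl)-2,3-O-isopropylidene-4-O-methyl-D-arabinose diethyl dithioacetal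
Conditions: MeI (3 equiv) present first, then NaH (1.3 equiv), THF/DMF (4:1), 0 °C
Reagents that add atoms: iodomethane, CI
Why: Williamson etherification; with MeI already present the alkoxide should be trapped before a 1,2-shift of the bulky silyl group, and S-methylation of the thioacetal is slow at 0 °C.

Step 6
Reactants: 7 5-O-(tert-butyldiphenylsilyl)-2,3-O-isopropylidene-4-O-methyl-D-arabinose diethyl dithioacetal
Product: 8 2,3-O-isopropylidene-4-O-methyl-D-arabinose diethyl dithioacetal
Conditions: Bu4NF, THF, 0 °C → rt
Reagents that add atoms: none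
Why: fluoride-induced desilylation frees the primary alcohol without touching acetal, thioacetal or methyl ether.

Step 7
Reactants: 8 2,3-O-isopropylidene-4-O-methyl-D-arabinose diethyl dithioacetal
Product: 9 2,3-O-isopropylidene-4-O-methyl-D-arabino-pentodialdose 1-(diethyl dithioacetal)
Conditions: SO3·pyridine, DMSO, i-Pr2NEt, CH2Cl2, 0 °C; used crude at once
Reagents that add atoms: none
Why: Parikh–Doering oxidation; activated DMSO oxidises the primary alcohol, leaves the sulfides alone and is mild enough not to epimerise the α-methoxy aldehyde.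

Step 8
Reactants: 9 2,3-O-isopropylidene-4-O-methyl-D-arabino-pentodialdose 1-(diethyl dithioacetal); 10 triethyl phosphonoacetate
Product: 12 ethyl (Z)-5,6-dideoxy-6-iodo-2,3-O-isopropylidene-4-O-methyl-aldehydo-D-arabino-hept-5-enuronate diethyl dithioacetal, via iodophosphonate 11 (not isolated)
Conditions: 10 (1.3 equiv), NaH (1.3 equiv), THF, 0 °C; I2 (1.25 equiv); NaH (1.3 equiv); then 9, −20 → 0 °C
Reagents that add atoms: iodine, II
Why: iodo-Horner–Wadsworth–Emmons olefination; the stabilised anion of the iodophosphonate should place the ester trans to the sugar chain, so iodine is cis to C4 (Z), and the iodine is used up before the thioacetal-bearing aldehyde is added.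

Step 9
Reactants: 12 ethyl (Z)-iodo enoate
Product: 13 (Z)-5,6-dideoxy-6-iodo-2,3-O-isopropylidene-4-O-methyl-D-arabino-hept-5-enose diethyl dithioacetal
Conditions: i-Bu2AlH (2.5 equiv), CH2Cl2, −78 °C; aq. KNaC4H4O6 (potassium sodium tartrate)
Reagents that add atoms: none
Why: 1,2-reduction of the enoate to the allylic alcohol at low temperature keeps the alkenyl iodide and its geometry.

Step 10
Reactants: 13 (Z)-iodo allylic alcohol
Product: 14 (Z)-7-O-(tert-butyldimethylsilyl)-5,6-dideoxy-6-iodo-2,3-O-isopropylidene-4-O-methyl-D-arabino-hept-5-enose diethyl dithioacetal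
Conditions: TBSCl, imidazole, DMF, 0 °C → rt
Reagents that add atoms: tert-butyl(chloro)dimethylsilane, CC(C)(C)[Si](C)(C)Cl
Why: silylation without strong base avoids dehydroiodination; the silyl ether is a poor leaving group next to the later alkenylmetal and falls together with the acetonide in one acid step.

Step 11
Reactants: 14 silyl ether dithioacetal
Product: 15 (Z)-7-O-(tert-butyldimethylsilyl)-5,6-dideoxy-6-iodo-2,3-O-isopropylidene-4-O-methyl-aldehydo-D-arabino-hept-5-enose
Conditions: I2, NaHCO3, acetone/H2O (5:1), 0 °C; aq. Na2S2O3; dried by toluene azeotrope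
Reagents that add atoms: water, O
Why: iodine-promoted oxidative hydrolysis of the dithioacetal (S-iodination, thionium ion, capture by water) in buffered medium spares acetonide and silyl ether, and the α-carbon sits in the more stable trans-dioxolane, so it should not epimerise.

Step 12
Reactants: 15 iodoalkenyl aldehyde
Product: 19 cyclohexenol (target numbering: 1-OMe; 4-OH cis to O5; trans-fused 5,6-O-isopropylidene; 7-OTBS), via alkenylnickel iodide 16 (not isolated), via alkenylchromium dichloride 17 (not isolated), via chromium alkoxide 18 (not isolated)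
Conditions: CrCl2 (6 equiv), NiCl2 (5 mol %), degassed DMF, slow addition of 15 to 0.005 M, rt; aq. NH4Cl
Reagents that add atoms: none
Why: CrCl2 reduces NiCl2 to zerovalent nickel, which inserts into the alkenyl C–I bond with retention of the Z geometry (16); transmetalation hands the alkenyl group to trivalent chromium (17), a weakly basic nucleophile that leaves acetonide, methyl ether and silyl ether alone and adds only to the aldehyde, as in the known intramolecular Nozaki–Hiyama–Kishi closures of iodoalkenyl aldoses to carbasugar cyclohexenols. The ring closes 6-exo-trig: C3 attacks the carbonyl carbon C4, the C=O bond stays outside the ring and the cis C2=C3 bond ends up inside it, which only the Z iodide permits. C4 is the one new stereocentre and is set by the substrate: the trans-fused dioxolane holds O5 and O6 equatorial on the developing half-chair, so the forming C3–C4 bond lies anti to the C5–O bond in either transition state and the two differ only in where the carbonyl oxygen sits; a pseudoequatorial C4–O–Cr bond would eclipse the C7 arm on C3 (A(1,2) strain), so the oxygen should go pseudoaxial, which places the new hydroxyl cis to the equatorial O5. The step needs chemoselectivity (C–I over all other groups), cyclisation over intermolecular addition (high dilution; the Z alkene and the dioxolane already turn the chain ends toward each other) and facial selectivity at C4 (the allylic strain just named, acting on a ring conformation fixed by the acetonide). The chromium alkoxide 18 is hydrolysed on work-up.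

Step 13
Reactants: 19 cyclohexenol
Product: 20 tetraol (1-OMe; free OH at C4, C5, C6 and C7; O4 cis to O5; O5 trans to O6; O6 cis to OMe)
Conditions: 2 M aq. HCl/THF (1:3), rt; NaHCO3, concentration
Reagents that add atoms: none
Why: aqueous acid hydrolysis removes the strained trans-fused acetonide and the primary silyl ether in one operation, and the allylic C–O bonds at C1 and C4, flanked by oxygenated carbons, should not ionise under these conditions.

Step 14
Reactants: 20 tetraol
Product: 21 7-O-benzoyl triol
Conditions: BzCl (1.05 equiv), pyridine, −40 → −20 °C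
Reagents that add atoms: benzoyl chloride, O=C(Cl)c1ccccc1
Why: kinetic acylation at low temperature should pick the only primary (allylic) hydroxyl over the three secondary ones.

Step 15
Reactants: 21 7-O-benzoyl triol
Product: 22 [(3R,4R,5R,6R)-5-(benzoyloxy)-4,6-dihydroxy-3-methoxycyclohex-1-en-1-yl]methyl benzoate (target)
Conditions: Ph2BOCH2CH2NH2 (10 mol %), BzCl (1.2 equiv), i-Pr2NEt, MeCN, 0 °C → rt
Reagents that add atoms: benzoyl chloride, O=C(Cl)c1ccccc1
Why: borinic-acid-catalysed regioselective acylation of a cis-vicinal diol; the diphenylborinate chelates the only cis pair (O4/O5) and is acylated at the equatorial O5, while the pseudoaxial allylic O4 and O6 (no cis hydroxyl partner) stay free.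

**Compound list**

1 | D-arabinose | O=C[C@@H](O)[C@H](O)[C@H](O)CO | starting material
2 | ethanethiol | CCS | starting material
3 | D-arabinose diethyl dithioacetal | CCSC(SCC)[C@@H](O)[C@H](O)[C@H](O)CO | intermediate
4 | 2,3:4,5-di-O-isopropylidene-D-arabinose diethyl dithioacetal | CCSC(SCC)[C@H]1OC(C)(C)O[C@@H]1[C@H]2COC(C)(C)O2 | intermediate
5 | 2,3-O-isopropylidene-D-arabinose diethyl dithioacetal | CCSC(SCC)[C@H]1OC(C)(C)O[C@@H]1[C@H](O)CO | intermediate
6 | 5-O-(tert-butyldiphenylsilyl)-2,3-O-isopropylidene-D-arabinose diethyl dithioacetal | CCSC(SCC)[C@H]1OC(C)(C)O[C@@H]1[C@H](O)CO[Si](c2ccccc2)(c2ccccc2)C(C)(C)C | intermediate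
7 | 5-O-(tert-butyldiphenylsilyl)-2,3-O-isopropylidene-4-O-methyl-D-arabinose diethyl dithioacetal | CCSC(SCC)[C@H]1OC(C)(C)O[C@@H]1[C@H](OC)CO[Si](c2ccccc2)(c2ccccc2)C(C)(C)C | intermediate
8 | 2,3-O-isopropylidene-4-O-methyl-D-arabinose diethyl dithioacetal | CCSC(SCC)[C@H]1OC(C)(C)O[C@@H]1[C@H](OC)CO | intermediate
9 | 2,3-O-isopropylidene-4-O-methyl-D-arabino-pentodialdose 1-(diethyl dithioacetal) | CCSC(SCC)[C@H]1OC(C)(C)O[C@@H]1[C@H](OC)C=O | intermediate
10 | triethyl phosphonoacetate | CCOC(=O)CP(=O)(OCC)OCC | starting material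
11 | ethyl (diethoxyphosphoryl)iodoacetate (iodophosphonate, formed in the flask) | CCOC(=O)C(I)P(=O)(OCC)OCC | intermediate
12 | ethyl (Z)-5,6-dideoxy-6-iodo-2,3-O-isopropylidene-4-O-methyl-aldehydo-D-arabino-hept-5-enuronate diethyl dithioacetal | CCSC(SCC)[C@H]1OC(C)(C)O[C@@H]1[C@H](OC)/C=C(\I)C(=O)OCC | intermediate
13 | (Z)-5,6-dideoxy-6-iodo-2,3-O-isopropylidene-4-O-methyl-D-arabino-hept-5-enose diethyl dithioacetal | CCSC(SCC)[C@H]1OC(C)(C)O[C@@H]1[C@H](OC)/C=C(\I)CO | intermediate
14 | (Z)-7-O-(tert-butyldimethylsilyl)-5,6-dideoxy-6-iodo-2,3-O-isopropylidene-4-O-methyl-D-arabino-hept-5-enose diethyl dithioacetal | CCSC(SCC)[C@H]1OC(C)(C)O[C@@H]1[C@H](OC)/C=C(\I)CO[Si](C)(C)C(C)(C)C | intermediate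
15 | (Z)-7-O-(tert-butyldimethylsilyl)-5,6-dideoxy-6-iodo-2,3-O-isopropylidene-4-O-methyl-aldehydo-D-arabino-hept-5-enose | O=C[C@H]1OC(C)(C)O[C@@H]1[C@H](OC)/C=C(\I)CO[Si](C)(C)C(C)(C)C | intermediate
16 | alkenylnickel iodide from 15 (NiI in place of I; divalent nickel; formed in the flask) | O=C[C@H]1OC(C)(C)O[C@@H]1[C@H](OC)/C=C(\[Ni]I)CO[Si](C)(C)C(C)(C)C | intermediate
17 | alkenylchromium dichloride from 15 (CrCl2 in place of I; trivalent chromium; formed in the flask) | O=C[C@H]1OC(C)(C)O[C@@H]1[C@H](OC)/C=C(\[Cr](Cl)Cl)CO[Si](C)(C)C(C)(C)C | intermediate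
18 | dichlorochromium 4-alkoxide of 19 (formed in the flask) | CO[C@@H]1C=C(CO[Si](C)(C)C(C)(C)C)[C@@H](O[Cr](Cl)Cl)[C@H]2OC(C)(C)O[C@H]12 | intermediate
19 | cyclohexenol, target numbering: 3-[(tert-butyldimethylsilyloxy)methyl]-1-methoxycyclohex-2-ene with 4-OH and trans-fused 5,6-O-isopropylidene; 4-OH cis to O5, O6 cis to OMe (1R,4R,5R,6R) | CO[C@@H]1C=C(CO[Si](C)(C)C(C)(C)C)[C@@H](O)[C@H]2OC(C)(C)O[C@H]12 | intermediate
20 | tetraol, target numbering: 3-(hydroxymethyl)-1-methoxycyclohex-2-ene-4,5,6-triol; O4 cis to O5, O5 trans to O6, O6 cis to OMe | CO[C@@H]1C=C(CO)[C@@H](O)[C@@H](O)[C@@H]1O | intermediate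
21 | 7-O-benzoyl triol (same ring configuration as 20) | CO[C@@H]1C=C(COC(=O)c2ccccc2)[C@@H](O)[C@@H](O)[C@@H]1O | intermediate
22 | [(3R,4R,5R,6R)-5-(benzoyloxy)-4,6-dihydroxy-3-methoxycyclohex-1-en-1-yl]methyl benzoate | CO[C@@H]1C=C(COC(=O)c2ccccc2)[C@@H](O)[C@@H](OC(=O)c2ccccc2)[C@@H]1O | target

**Step count**

Total: 15 steps. Longest linear sequence: 15 steps (1 → 22).

**Steps most likely to fail**

Step 12. The two faces of the aldehyde may not be well differentiated in the closure, so that a large share of the alcohol with the C4 oxygen trans to O5 forms. The fallback sets out from 15 and comes back at 19. The same nickel/chromium closure is run and the two alcohols are separated. The unwanted C4-epimeric cyclohexenol F1 (hydroxyl pseudoequatorial, trans to O5) is inverted in a Mitsunobu reaction (PPh3, DIAD, 4-nitrobenzoic acid, THF, 0 °C → rt). Axial attack on the oxyphosphonium should give the inverted 4-nitrobenzoate F2, with the ester cis to O5. K2CO3 in MeOH then releases 19 and leaves the acetonide and silyl ether in place.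

Step 8. Geometric control in the olefination may erode (the E isomer, with iodine trans to C4, cannot cyclise), or the iodophosphonate may scramble its halogen. The fallback sets out from 9 and comes back at 19. Wittig olefination of 9 with the stabilised ylide ethyl bromo(triphenylphosphoranylidene)acetate (CH2Cl2, rt) should give the (Z)-α-bromo enoate F3 with bromine cis to C4. Reduction with i-Bu2AlH gives the bromo allylic alcohol F4, TBSCl/imidazole the silyl ether F5, and I2/NaHCO3 in aqueous acetone the bromo aldehyde F6. This alkenyl bromide is then closed under nickel/chromium conditions with more catalyst (CrCl2, NiCl2 10 mol %, DMSO, rt → 50 °C) to give 19.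

Step 15. Acylation may go to O6 or O4 instead of O5, or a second acyl group may be taken up. The fallback sets out from 21 and comes back at 22. The triol 21 is heated with Bu2SnO (MeOH, reflux, then toluene azeotrope) to form the 4,5-O-dibutylstannylene acetal F7 on the cis-diol. Stoichiometric BzCl (1.0 equiv, toluene, 0 °C → rt) should then acylate the equatorial oxygen O5 of the tin acetal, giving 22 after aqueous work-up.

**Further compounds**

F1 | step 12 | C4 epimer of 19 (4-OH trans to O5) | CO[C@@H]1C=C(CO[Si](C)(C)C(C)(C)C)[C@H](O)[C@H]2OC(C)(C)O[C@H]12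
F2 | step 12 | 4-O-(4-nitrobenzoyl) derivative of 19 (ester cis to O5) | CO[C@@H]1C=C(CO[Si](C)(C)C(C)(C)C)[C@@H](OC(=O)c3ccc(cc3)[N+](=O)[O-])[C@H]2OC(C)(C)O[C@H]12
F3 | step 8 | ethyl (Z)-6-bromo-5,6-dideoxy-2,3-O-isopropylidene-4-O-methyl-aldehydo-D-arabino-hept-5-enuronate diethyl dithioacetal | CCSC(SCC)[C@H]1OC(C)(C)O[C@@H]1[C@H](OC)/C=C(\Br)C(=O)OCC
F4 | step 8 | (Z)-6-bromo-5,6-dideoxy-2,3-O-isopropylidene-4-O-methyl-D-arabino-hept-5-enose diethyl dithioacetal | CCSC(SCC)[C@H]1OC(C)(C)O[C@@H]1[C@H](OC)/C=C(\Br)CO
F5 | step 8 | 7-O-(tert-butyldimethylsilyl) ether of F4 | CCSC(SCC)[C@H]1OC(C)(C)O[C@@H]1[C@H](OC)/C=C(\Br)CO[Si](C)(C)C(C)(C)C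
F6 | step 8 | (Z)-6-bromo-7-O-(tert-butyldimethylsilyl)-5,6-dideoxy-2,3-O-isopropylidene-4-O-methyl-aldehydo-D-arabino-hept-5-enose | O=C[C@H]1OC(C)(C)O[C@@H]1[C@H](OC)/C=C(\Br)CO[Si](C)(C)C(C)(C)C
F7 | step 15 | 4,5-O-dibutylstannylene acetal of 21 | CO[C@@H]1C=C(COC(=O)c2ccccc2)[C@H]2O[Sn](CCCC)(CCCC)O[C@H]2[C@@H]1O
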